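## Retrosynthetic overview

1. 37 ⇐ 34 by three finishing operations. A C3≡C4 enyne that masks the Z-diene is semihydrogenated. Chloride displaces a 6R-hydroxyl by SN2, so chlorine enters only after the radical step. O14 is then acetylated.
2. 34 ⇐ 31, disconnection C1–C10. The cyclohexane (C1, C10, C11, C12, C13, C14) shares only this bond with the ten-membered ring (C1 to C10). Both rings are therefore cut out of one 14-membered carbocycle by a transannular epoxide-opening radical cyclization with Cp2TiCl.
3. Enabling feature: C14–O sits next to the quaternary C1(C15H3), and the exocyclic C11=C20 methylene sits next to C10–H. This pattern is what remains after three events: a C1/C14 oxirane opens to a tertiary C1 radical, the radical adds 6-endo to a C10=C11(CH3) olefin, and a hydrogen atom is lost from C20.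
4. 31 ⇐ Shi epoxidation, NHK closure C5–C6, alkynylation C2–C3, cross metathesis C14=C1, allylation C12–C13 and Wittig C10=C11. L-Arabinose C1 to C5 become C6 to C10: C7 and C9 are kept, and C8 is set on the derived 3-ulose by a Reformatsky addition that also brings C17 to C19.
5. Ring order: γ-lactone (step 5) → 14-membered carbocycle (step 19) → cyclohexane last (step 23). The new C1–C10 bond leaves the rest of the perimeter as the ten-membered ring.

Key step: step 23

**Numbering (briarane), used for all intermediates.**
- C1: quaternary ring-fusion carbon, bears C15H3.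
- C2: CH(OAc) next to C1 in the ten-membered ring.
- C3=C4: Z-olefin.
- C5: bears =C16H2.
- C6: CHCl.
- C7: lactone O–CH.
- C8: C(OH).
- C9: CH(OAc).
- C10: ring-fusion CH.
- C11: bears =C20H2.
- C12: CH(OAc).
- C13: CH2.
- C14: CH(OAc).
- C17: lactone CH, bears C18H3.
- C19: lactone C=O.
- The α face is the cyclohexane face opposite to C15.

**Where each stereocentre is set.**
- C7 and C9: from L-arabinose.
- C8: step 4.
- C17: step 7.
- C12: step 11.
- C2: step 16.
- C6: step 21, inverted in step 25.
- C14: step 22.
- C1 and C10: step 23.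

CIP letters change along the route where substituent ranks change. The spatial arrangement does not change unless a step says so.

**Remark (assumption).** The antipode of the ProPhenol ligand in step 16 is specified by the aldehyde face it must attack (Si face at C2), not by its own descriptor.

## Route

Step 1
Reactants: 1 L-arabinose
Product: 2 5-O-(tert-butyldiphenylsilyl)-L-arabinofuranose (anomer mixture)
Conditions: TBDPSCl (1.05 equiv), pyridine, 0 °C to rt
Reagents that add atoms: tert-butyl(chloro)diphenylsilane, CC(C)(C)[Si](Cl)(c1ccccc1)c1ccccc1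
Why: Selective silylation of a primary alcohol: only the furanose form of 1 offers a primary hydroxyl, so O5 silylation pulls the tautomeric equilibrium into 2 and touches no stereocentre.

Step 2
Reactants: 2 5-O-TBDPS-L-arabinofuranose
Product: 3 5-O-TBDPS-1,2-O-isopropylidene-β-L-arabinofuranose
Conditions: Me2C(OMe)2, p-TsOH (cat.), acetone, rt
Reagents that add atoms: 2,2-dimethoxypropane, COC(C)(C)OC
Why: Acid-catalysed acetonide formation (transketalization) takes the only cis-1,2-diol, O1/O2 of the β-anomer, which fixes the anomeric centre and leaves O3–H free.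

Step 3
Reactants: 3 acetonide
Product: 4 5-O-TBDPS-1,2-O-isopropylidene-β-L-threo-pentofuranos-3-ulose
Conditions: Dess–Martin periodinane, pyridine, CH2Cl2, 0 °C to rt
Reagents that add atoms: none
Why: Dess–Martin oxidation is neutral enough to give the 3-ulose without epimerization of the adjacent sugar C4 (later C9).

Step 4
Reactants: 4 3-ulose; 5 tert-butyl 2-bromopropanoate
Product: 7 tert-butyl 2-(5-O-TBDPS-1,2-O-isopropylidene-β-L-lyxofuranos-3-C-yl)propanoate (3-OH cis to the acetonide; C17 epimers), via bromozinc enolate 6 (not isolated)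
Conditions: Zn dust (activated), THF, 0 °C to rt; then cold dilute HCl
Reagents that add atoms: none
Why: Reformatsky reaction: the weakly basic zinc enolate 6 adds to the ketone from the convex face, because the acetonide and the CH2OTBDPS arm both lie on the concave face of the cis-fused bicycle, which sets C8, while C17 forms as a mixture that step 7 corrects.

Step 5
Reactants: 7 Reformatsky adduct
Product: 9 (4R,5R)-5-(1,3-dithian-2-yl)-4-hydroxy-4-[(1S)-1-hydroxy-2-(TBDPS-oxy)ethyl]-3-methyloxolan-2-one (7R,8R,9S; C17 epimers), via dithiane hydroxy acid 8 (not isolated)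
Conditions: HS(CH2)3SH (1.5 equiv), CF3CO2H/CH2Cl2 1:3, 0 °C to rt
Reagents that add atoms: propane-1,3-dithiol, SCCCS
Why: Transthioacetalization opens the furanose to the acyclic dithiane 8 while the same acid cleaves the tert-butyl ester, and reversible acid-catalysed γ-lactonization chooses O7 over O9 because only the O7 lactone carries its two large residues (dithiane on C7, C9 chain on C8) trans on the five-membered ring.

Step 6
Reactants: 9 dithiane lactone diol
Product: 10 C9 acetate of 9 (7R,8R,9S; C17 epimers)
Conditions: Ac2O (1.2 equiv), pyridine, DMAP (cat.), 0 °C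
Reagents that add atoms: acetic anhydride, CC(=O)OC(C)=O
Why: Standard acylation: the secondary C9 hydroxyl is esterified while the tertiary C8 hydroxyl stays free, which also blocks any later translactonization to O9.

Step 7
Reactants: 10 C9 acetate (C17 epimers)
Product: 11 C9 acetate, single isomer (7R,8R,9S,17R)
Conditions: DBU (0.3 equiv), toluene, rt to 40 °C
Reagents that add atoms: none
Why: Base-catalysed epimerization next to the lactone carbonyl (thermodynamic control) funnels both C17 epimers into the isomer whose C18 methyl group is trans to the bulky C9 chain and cis to the small C8 hydroxyl, the configuration of 37.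

Step 8
Reactants: 11 silyl ether
Product: 12 primary C10 alcohol (7R,8R,9S,17R)
Conditions: HF·pyridine, pyridine/THF, 0 °C to rt
Reagents that add atoms: none
Why: Fluoride-mediated desilylation in an acidic medium frees the primary C10 hydroxyl without acetyl migration from O9.

Step 9
Reactants: 12 primary alcohol
Product: 13 C10 aldehyde (7R,8R,9R,17R; the letter at C9 changes by rank only)
Conditions: Dess–Martin periodinane, pyridine, dry CH2Cl2, 0 °C
Reagents that add atoms: none
Why: Dess–Martin oxidation under anhydrous buffered conditions gives the α-acetoxy aldehyde without epimerization at C9 and leaves the dithiane intact.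

Step 10
Reactants: 13 C10 aldehyde; 14 2-(triphenylphosphoranylidene)propanal
Product: 15 (10E)-enal with C12 as the aldehyde carbon (7R,8R,9S,17R)
Conditions: toluene, 60 °C
Reagents that add atoms: none
Why: Wittig olefination with a stabilised ylide gives the E-trisubstituted enal (C9 trans to C12), the α-oxygenated aldehyde 13 being more reactive than the enal that is formed.

Step 11
Reactants: 15 enal; 16 allyltributylstannane
Product: 17 (12R)-homoallylic alcohol (7R,8R,9S,12R,17R; 10E)
Conditions: (R)-BINOL (20 mol %), Ti(OiPr)4 (20 mol %), 4 Å MS, CH2Cl2, −20 °C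
Reagents that add atoms: none
Why: Keck asymmetric allylation: the (R)-BINOL–titanium Lewis acid directs the allylstannane to the Re face of the enal in a 1,2-addition, which sets 12R under catalyst control.

Step 12
Reactants: 17 homoallylic alcohol
Product: 18 C9,C12 diacetate with terminal olefin
Conditions: Ac2O, pyridine, DMAP (cat.), 0 °C to rt
Reagents that add atoms: acetic anhydride, CC(=O)OC(C)=O
Why: Standard acylation installs the C12 acetate of the target, the tertiary C8 hydroxyl being too hindered to react.

Step 13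
Reactants: 18 terminal olefin; 19 methacrolein
Product: 20 (E)-2-methylenal with C2 as the aldehyde carbon (7R,8R,9S,12R,17R; C10=C11 E, C14=C1 E)
Conditions: second-generation Hoveyda–Grubbs catalyst (5 mol %), CH2Cl2, 40 °C
Reagents that add atoms: none
Why: Olefin cross metathesis of the terminal olefin with methacrolein gives the thermodynamically favoured E-2-methylenal, the trisubstituted C10=C11 olefin being inert to the catalyst.

Step 14
Reactants: 21 4-(trimethylsilyl)but-3-yn-2-one
Product: 22 4-(trimethylsilyl)but-1-en-3-yn-2-yl trifluoromethanesulfonate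
Conditions: Tf2O (1.2 equiv), 2,6-di-tert-butyl-4-methylpyridine (1.3 equiv), CH2Cl2, 0 °C to rt
Reagents that add atoms: trifluoromethanesulfonic anhydride, O=S(=O)(OS(=O)(=O)C(F)(F)F)C(F)(F)F
Why: Enol triflate formation from an alkynyl methyl ketone with a hindered non-nucleophilic base, in which only the methyl group can enolize.

Step 15
Reactants: 22 silylated enynyl triflate
Product: 23 but-1-en-3-yn-2-yl trifluoromethanesulfonate (carries C3, C4, C5, C16)
Conditions: Bu4NF, AcOH, THF, 0 °C; used as a solution
Reagents that add atoms: none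
Why: Buffered fluoride protodesilylation of the alkynylsilane leaves the alkenyl triflate untouched.

Step 16
Reactants: 20 enal; 23 enynyl triflate
Product: 25 C2 propargylic alcohol (2R,7R,8R,9S,12R,17R; C2–O oriented as in 37), via alkynylzinc reagent 24 (not isolated)
Conditions: Me2Zn (3 equiv), ProPhenol ligand (20 mol %, antipode that directs Si-face attack), Ph3P=O (40 mol %), toluene, 4 °C; then aq. NH4Cl
Reagents that add atoms: none
Why: Zinc–ProPhenol catalysed asymmetric alkynylation of an α,β-unsaturated aldehyde delivers 24 to the Si face of the C2 aldehyde under catalyst control, while lactone, acetates, dithiane and alkenyl triflate are inert to the organozinc.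

Step 17
Reactants: 25 propargylic alcohol
Product: 26 C2,C9,C12 triacetate
Conditions: Ac2O, pyridine, DMAP (cat.), 0 °C
Reagents that add atoms: acetic anhydride, CC(=O)OC(C)=O
Why: Standard acylation installs the C2 acetate of the target and protects O2 against the oxidation in step 20.

Step 18
Reactants: 26 dithiane
Product: 27 C6 aldehyde (2R,7R,8R,9S,12R,17R)
Conditions: MeI (excess), CaCO3, MeCN/H2O 9:1, 40 °C
Reagents that add atoms: water, O
Why: Alkylative hydrolysis of the dithiane (S-methylation, then hydrolysis) is neutral and non-oxidative, so the olefins, the alkenyl triflate and the allylic acetates survive and C7 is not epimerized.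

Step 19
Reactants: 27 aldehyde–alkenyl triflate
Product: 28 14-membered enynol fused to the γ-lactone (C6 epimers)
Conditions: CrCl2 (8 equiv), NiCl2 (0.1 equiv), DMF/THF, 27 added slowly to 0.002 M, rt
Reagents that add atoms: none
Why: Intramolecular Nozaki–Hiyama–Kishi reaction: nickel-catalysed activation of the alkenyl triflate, transmetalation to chromium and chemoselective addition to the aldehyde close the C5–C6 bond at high dilution, and the C6 configuration is irrelevant because step 20 erases it.

Step 20
Reactants: 28 macrocyclic enynol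
Product: 29 macrocyclic C6 enynone (2R,7R,8R,9S,12R,17R)
Conditions: Dess–Martin periodinane, pyridine, CH2Cl2, 0 °C
Reagents that add atoms: none
Why: Dess–Martin oxidation of the only secondary alcohol present, the tertiary C8 hydroxyl being inert.

Step 21
Reactants: 29 enynone
Product: 30 (6R)-macrocyclic enynol (2R,6R,7S,8R,9S,12R,17R; O6 and O7 syn)
Conditions: NaBH4, CeCl3·7H2O, MeOH, −78 °C
Reagents that add atoms: none
Why: Luche 1,2-reduction: in the polar Felkin–Anh conformer, reinforced by cerium bridging the ketone and the cis C8 hydroxyl, hydride attacks anti to the C7–O bond and gives the 6R alcohol.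

Step 22
Reactants: 30 macrocyclic trienyne
Product: 31 (1R,14S)-1,14-epoxide (1R,2S,6R,7S,8R,9S,12R,14S,17R)
Conditions: L-fructose-derived Shi ketone (0.3 equiv), KHSO5 (as 2KHSO5·KHSO4·K2SO4), K2CO3, Bu4NHSO4 (cat.), MeCN/CH2(OMe)2/aq. Na2B4O7 buffer, 0 °C
Reagents that add atoms: potassium peroxymonosulfate, [K+].[O-]S(=O)(=O)OO
Why: Shi epoxidation (chiral dioxirane, spiro transition state) delivers oxygen to the face of the E-trisubstituted C14=C1 olefin that makes C14 S, and it picks this olefin because C10=C11 is deactivated by two allylic acetates and C5=C16 by the conjugated alkyne; the configuration created at C1 does not matter, since step 23 makes C1 planar.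

Step 23
Reactants: 31 macrocyclic epoxide
Product: 34 tricyclic enyne triol triacetate (1R,2S,6R,7S,8R,9S,10S,12R,14S,17R; free OH at C6, C8, C14), via C1 radical 32 (not isolated), via C11 radical 33 (not isolated)
Conditions: Cp2TiCl2 (2.5 equiv), Mn dust (8 equiv), degassed THF, rt, 31 added over 2 h to 0.003 M; then cold 1 M HCl
Reagents that add atoms: none
Why: Proposed new method: Cp2TiCl (trivalent titanium, made in the flask) coordinates the oxirane oxygen of 31 and transfers one electron, so that the C1–O bond breaks to the more substituted, planar tertiary radical 32 while the C14–O stereocentre stays intact; 32 adds across the ring to C10, and the resulting tertiary C11 radical 33, too hindered to be captured as an alkyltitanium, loses a hydrogen atom from the C20 methyl group to a second Cp2TiCl (mixed disproportionation), which creates the C11=C20 methylene. The closest known reaction type is the Cp2TiCl-mediated 6-endo cyclization of epoxypolyprenes and its transannular version on ten-membered epoxygermacrolides, both ending in exocyclic olefins; new is the use on a 14-membered carbocycle to cut out a six- and a ten-membered ring at once. The cyclohexane closes 6-endo-trig along the C14–C13–C12 tether, and the ten-membered ring is the same bond seen as a 10-exo-trig closure along the C2-to-C9 tether. C10 is controlled by allylic 1,3-strain in the E-olefin: the C20 methyl group forces H9 into the olefin plane, the quaternary C8 and the C9 acetate then cover opposite faces, and C1 enters anti to C8, which places H10 on the α face. C1 is controlled by the chair-like transition state that the E-geometry imposes: the C9 and C2 branches, tied together by the rigid enyne–lactone bridge, both sit pseudo-equatorial, so that C15 ends axial and trans to H10, with the C12 acetate (kept off C20 by allylic 1,2-strain) and the C14–O–Ti bond pseudo-axial on the α face as in 37. The step needs 6-endo over 5-exo attack (secured by the fully substituted C11, which would otherwise have to become a second quaternary centre), chemoselectivity (the oxirane is the only group that Cp2TiCl reduces, chlorine is still absent, and the linear C3≡C4 unit keeps C4, C5 and C16 out of reach of C1) and exocyclic termination (the C20 hydrogens are the only unhindered ones next to C11).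

Step 24
Reactants: 34 ten-membered-ring enyne
Product: 35 (3Z)-3,5(16)-diene (1R,2S,6R,7S,8R,9S,10S,12R,14S,17R)
Conditions: H2 (1 atm), Pd/CaCO3 poisoned with Pb(OAc)2, quinoline, EtOAc, rt, stopped after one equivalent
Reagents that add atoms: none
Why: Lindlar semihydrogenation adds H2 syn to the ring alkyne and gives the Z-C3=C4 olefin, the 1,1-disubstituted olefins being reduced much more slowly on the poisoned catalyst.

Step 25
Reactants: 35 dienyl alcohol
Product: 36 (6S)-chloride (1R,2S,6S,7R,8R,9S,10S,12R,14S,17R; free OH at C8 and C14)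
Conditions: PPh3 (1.3 equiv), Cl3CC(O)CCl3 (3 equiv), 2,6-lutidine, CH2Cl2, −20 to 0 °C
Reagents that add atoms: hexachloroacetone, ClC(Cl)(Cl)C(=O)C(Cl)(Cl)Cl
Why: Appel-type chlorination: chloride displaces the alkoxyphosphonium group by SN2 with inversion (6R to 6S) and without allylic transposition, while the neopentyl C14 and the tertiary C8 hydroxyls are too hindered to be activated.

Step 26
Reactants: 36 chloride
Product: 37 target CNP0164748.1 (1R,2S,6S,7R,8R,9S,10S,12R,14S,17R)
Conditions: Ac2O, Et3N, DMAP, CH2Cl2, rt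
Reagents that add atoms: acetic anhydride, CC(=O)OC(C)=O
Why: DMAP-catalysed acylation esterifies the last secondary hydroxyl (C14) and leaves the tertiary C8 hydroxyl free, as in the target.

## Compound list

1 | L-arabinose | OC[C@H](O)[C@H](O)[C@@H](O)C=O | starting material
2 | 5-O-TBDPS-L-arabinofuranose (anomer mixture) | CC(C)(C)[Si](c1ccccc1)(c1ccccc1)OC[C@@H]1OC(O)[C@H](O)[C@H]1O | intermediate
3 | 5-O-TBDPS-1,2-O-isopropylidene-β-L-arabinofuranose | CC(C)(C)[Si](c1ccccc1)(c1ccccc1)OC[C@@H]1O[C@@H]2OC(C)(C)O[C@@H]2[C@H]1O | intermediate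
4 | 5-O-TBDPS-1,2-O-isopropylidene-β-L-threo-pentofuranos-3-ulose | CC(C)(C)[Si](c1ccccc1)(c1ccccc1)OC[C@@H]1O[C@@H]2OC(C)(C)O[C@@H]2C1=O | intermediate
5 | tert-butyl 2-bromopropanoate (racemic) | CC(Br)C(=O)OC(C)(C)C | starting material
6 | bromozinc enolate of tert-butyl propanoate (not isolated) | CC([Zn]Br)C(=O)OC(C)(C)C | intermediate
7 | Reformatsky adduct, 3-C-branched β-L-lyxofuranose (C17 epimers) | CC(C)(C)[Si](c1ccccc1)(c1ccccc1)OC[C@@H]1O[C@@H]2OC(C)(C)O[C@@H]2[C@@]1(O)C(C)C(=O)OC(C)(C)C | intermediate
8 | open-chain dithiane hydroxy acid (not isolated) | CC(C)(C)[Si](c1ccccc1)(c1ccccc1)OC[C@H](O)[C@](O)(C(C)C(=O)O)[C@@H](O)C1SCCCS1 | intermediate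
9 | dithiane lactone diol (C17 epimers) | CC(C)(C)[Si](c1ccccc1)(c1ccccc1)OC[C@H](O)[C@]1(O)C(C)C(=O)O[C@H]1C2SCCCS2 | intermediate
10 | C9 acetate (C17 epimers) | CC(C)(C)[Si](c1ccccc1)(c1ccccc1)OC[C@H](OC(C)=O)[C@]1(O)C(C)C(=O)O[C@H]1C2SCCCS2 | intermediate
11 | C9 acetate, 17R | CC(C)(C)[Si](c1ccccc1)(c1ccccc1)OC[C@H](OC(C)=O)[C@]1(O)[C@@H](C)C(=O)O[C@H]1C2SCCCS2 | intermediate
12 | primary C10 alcohol | OC[C@H](OC(C)=O)[C@]1(O)[C@@H](C)C(=O)O[C@H]1C2SCCCS2 | intermediate
13 | C10 aldehyde | O=C[C@H](OC(C)=O)[C@]1(O)[C@@H](C)C(=O)O[C@H]1C2SCCCS2 | intermediate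
14 | 2-(triphenylphosphoranylidene)propanal | CC(C=O)=P(c1ccccc1)(c1ccccc1)c1ccccc1 | starting material
15 | (10E)-C12 enal | O=C/C(C)=C/[C@H](OC(C)=O)[C@]1(O)[C@@H](C)C(=O)O[C@H]1C2SCCCS2 | intermediate
16 | allyltributylstannane | C=CC[Sn](CCCC)(CCCC)CCCC | starting material
17 | (12R)-homoallylic alcohol | C=CC[C@@H](O)/C(C)=C/[C@H](OC(C)=O)[C@]1(O)[C@@H](C)C(=O)O[C@H]1C2SCCCS2 | intermediate
18 | C9,C12 diacetate, terminal olefin | C=CC[C@@H](OC(C)=O)/C(C)=C/[C@H](OC(C)=O)[C@]1(O)[C@@H](C)C(=O)O[C@H]1C2SCCCS2 | intermediate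
19 | methacrolein | C=C(C)C=O | starting material
20 | C2 enal | O=C/C(C)=C/C[C@@H](OC(C)=O)/C(C)=C/[C@H](OC(C)=O)[C@]1(O)[C@@H](C)C(=O)O[C@H]1C2SCCCS2 | intermediate
21 | 4-(trimethylsilyl)but-3-yn-2-one | CC(=O)C#C[Si](C)(C)C | starting material
22 | 4-(trimethylsilyl)but-1-en-3-yn-2-yl triflate | C=C(OS(=O)(=O)C(F)(F)F)C#C[Si](C)(C)C | intermediate
23 | but-1-en-3-yn-2-yl triflate | C=C(OS(=O)(=O)C(F)(F)F)C#C | intermediate
24 | methyl(alkynyl)zinc reagent from 23 (not isolated) | C=C(OS(=O)(=O)C(F)(F)F)C#C[Zn]C | intermediate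
25 | C2 propargylic alcohol | C=C(OS(=O)(=O)C(F)(F)F)C#C[C@H](O)/C(C)=C/C[C@@H](OC(C)=O)/C(C)=C/[C@H](OC(C)=O)[C@]1(O)[C@@H](C)C(=O)O[C@H]1C2SCCCS2 | intermediate
26 | C2,C9,C12 triacetate | C=C(OS(=O)(=O)C(F)(F)F)C#C[C@H](OC(C)=O)/C(C)=C/C[C@@H](OC(C)=O)/C(C)=C/[C@H](OC(C)=O)[C@]1(O)[C@@H](C)C(=O)O[C@H]1C2SCCCS2 | intermediate
27 | C6 aldehyde | C=C(OS(=O)(=O)C(F)(F)F)C#C[C@H](OC(C)=O)/C(C)=C/C[C@@H](OC(C)=O)/C(C)=C/[C@H](OC(C)=O)[C@]1(O)[C@@H](C)C(=O)O[C@H]1C=O | intermediate
28 | macrocyclic enynol (C6 epimers) | C/C1=C\[C@H](OC(C)=O)[C@]2(O)[C@@H](C)C(=O)O[C@H]2C(O)C(=C)C#C[C@H](OC(C)=O)/C(C)=C/C[C@H]1OC(C)=O | intermediate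
29 | macrocyclic enynone | C/C1=C\[C@H](OC(C)=O)[C@]2(O)[C@@H](C)C(=O)O[C@H]2C(=O)C(=C)C#C[C@H](OC(C)=O)/C(C)=C/C[C@H]1OC(C)=O | intermediate
30 | (6R)-macrocyclic enynol | C/C1=C\[C@H](OC(C)=O)[C@]2(O)[C@@H](C)C(=O)O[C@H]2[C@H](O)C(=C)C#C[C@H](OC(C)=O)/C(C)=C/C[C@H]1OC(C)=O | intermediate
31 | (1R,14S)-macrocyclic epoxide | C/C1=C\[C@H](OC(C)=O)[C@]2(O)[C@@H](C)C(=O)O[C@H]2[C@H](O)C(=C)C#C[C@H](OC(C)=O)[C@]3(C)O[C@H]3C[C@H]1OC(C)=O | intermediate
32 | β-titanoxy C1 radical (not isolated) | C/C1=C\[C@H](OC(C)=O)[C@]2(O)[C@@H](C)C(=O)O[C@H]2[C@H](O)C(=C)C#C[C@H](OC(C)=O)[C](C)[C@@H](O[Ti](Cl)(C3C=CC=C3)C3C=CC=C3)C[C@H]1OC(C)=O | intermediate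
33 | cyclized C11 radical (not isolated) | C[C]1[C@@H]2[C@H](OC(C)=O)[C@]3(O)[C@@H](C)C(=O)O[C@H]3[C@H](O)C(=C)C#C[C@H](OC(C)=O)[C@@]2(C)[C@@H](O[Ti](Cl)(C4C=CC=C4)C4C=CC=C4)C[C@H]1OC(C)=O | intermediate
34 | tricyclic enyne (OH at C6, C8, C14) | C=C1[C@@H]2[C@H](OC(C)=O)[C@]3(O)[C@@H](C)C(=O)O[C@H]3[C@H](O)C(=C)C#C[C@H](OC(C)=O)[C@@]2(C)[C@@H](O)C[C@H]1OC(C)=O | intermediate
35 | (3Z)-diene | C=C1[C@@H]2[C@H](OC(C)=O)[C@]3(O)[C@@H](C)C(=O)O[C@H]3[C@H](O)C(=C)/C=C\[C@H](OC(C)=O)[C@@]2(C)[C@@H](O)C[C@H]1OC(C)=O | intermediate
36 | (6S)-chloride | C=C1[C@@H]2[C@H](OC(C)=O)[C@]3(O)[C@@H](C)C(=O)O[C@H]3[C@@H](Cl)C(=C)/C=C\[C@H](OC(C)=O)[C@@]2(C)[C@@H](O)C[C@H]1OC(C)=O | intermediate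
37 | CNP0164748.1 | C=C1[C@@H]2[C@H](OC(C)=O)[C@]3(O)[C@@H](C)C(=O)O[C@H]3[C@@H](Cl)C(=C)/C=C\[C@H](OC(C)=O)[C@@]2(C)[C@@H](OC(C)=O)C[C@H]1OC(C)=O | target

## Step count and risks

Total step count: 26.
Longest linear sequence: 24 (steps 1 to 13 and 16 to 26). Steps 14 and 15 form the side branch.

**1. Step 23 (key step).**
- What may go wrong: the tertiary C1 radical may be quenched before it reaches C10, either by hydrogen loss toward the C14 allylic alcohol or by reduction. Alternatively, the pseudo-axial C14–O–Ti bond may tip the facial preference at C10=C11, so that facial selectivity is poor.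

**2. Step 19.**
- What may go wrong: intermolecular coupling (oligomerization) or protonation of the alkenylchromium species may outrun closure of the 14-membered ring onto the hindered α-branched aldehyde.
- Fallback: it sets out from 20 and comes back at 29. The ring-closing bond is moved from C5–C6 to C3≡C4.
- The zinc–ProPhenol alkynylation of step 16 is run with propyne to give the propynyl carbinol F1, which is acetylated to the triacetate F2.
- MeI/CaCO3 then unmasks the aldehyde F3.
- An intermolecular Nozaki–Hiyama–Kishi coupling (CrCl2, NiCl2 cat.) with pent-1-en-3-yn-2-yl triflate F4 gives the acyclic enynol F5. F4 is made from commercial pent-3-yn-2-one with Tf2O and the hindered pyridine of step 14.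
- Dess–Martin oxidation of F5 gives the acyclic enynone F6.
- Ring-closing alkyne metathesis of the two methyl-capped alkynes closes the macrocycle with loss of but-2-yne and delivers 29. Conditions: Mo(CC6H4OMe-4)(OSiPh3)3, 5 Å MS, toluene, high dilution.

**3. Step 25.**
- What may go wrong: chloride may attack at C16 (allylic transposition), or the activated dienyl alcohol may ionize with loss of configuration at C6.
- Fallback: it sets out from 34 and comes back at 36. The displacement is moved in front of the semihydrogenation.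
- The enynol 34 carries an electron-withdrawing alkynyl group on C5, which disfavours both ionization and attack at C16. It is treated with PPh3/hexachloroacetone to give the chloro enyne F7.
- The strained ring alkyne of F7 is then semihydrogenated over Pd/CaCO3 poisoned with Pb(OAc)2 and quinoline. This should be faster than C–Cl hydrogenolysis and gives 36.

## Further compounds

F1 | step 19 | propynyl carbinol | CC#C[C@H](O)/C(C)=C/C[C@@H](OC(C)=O)/C(C)=C/[C@H](OC(C)=O)[C@]1(O)[C@@H](C)C(=O)O[C@H]1C2SCCCS2
F2 | step 19 | propynyl triacetate | CC#C[C@H](OC(C)=O)/C(C)=C/C[C@@H](OC(C)=O)/C(C)=C/[C@H](OC(C)=O)[C@]1(O)[C@@H](C)C(=O)O[C@H]1C2SCCCS2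
F3 | step 19 | propynyl C6 aldehyde | CC#C[C@H](OC(C)=O)/C(C)=C/C[C@@H](OC(C)=O)/C(C)=C/[C@H](OC(C)=O)[C@]1(O)[C@@H](C)C(=O)O[C@H]1C=O
F4 | step 19 | pent-1-en-3-yn-2-yl triflate | CC#CC(=C)OS(=O)(=O)C(F)(F)F
F5 | step 19 | acyclic enynol (C6 epimers) | CC#C[C@H](OC(C)=O)/C(C)=C/C[C@@H](OC(C)=O)/C(C)=C/[C@H](OC(C)=O)[C@]1(O)[C@@H](C)C(=O)O[C@H]1C(O)C(=C)C#CC
F6 | step 19 | acyclic enynone | CC#C[C@H](OC(C)=O)/C(C)=C/C[C@@H](OC(C)=O)/C(C)=C/[C@H](OC(C)=O)[C@]1(O)[C@@H](C)C(=O)O[C@H]1C(=O)C(=C)C#CC
F7 | step 25 | (6S)-chloro enyne | C=C1[C@@H]2[C@H](OC(C)=O)[C@]3(O)[C@@H](C)C(=O)O[C@H]3[C@@H](Cl)C(=C)C#C[C@H](OC(C)=O)[C@@]2(C)[C@@H](O)C[C@H]1OC(C)=O
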